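The route rests on cutting the α-methylene-γ-butyrolactone (ring O–C6–C7–C11–C12) into CO2, a nucleophilic C11 and an electrophilic C6. In the key step a 2-lithioalkene at C11 is carboxylated (C11–C12) and the resulting acrylate opens the neighbouring Sharpless-derived C5–C6 epoxide at C6 with inversion (O–C6). This formal [3+2] annulation of CO2 exploits the 1,3-relationship of C11 and C6 across C7. It should deliver the trans-fused lactone and a diol that is cleaved to the C5 aldehyde. The precursor is a 2-bromoalkene carrying an epoxy alcohol and a dioxolane. Two Z-alkenes, two reagent-controlled epoxidations and a CrCl2/NiCl2 ring closure complete the ten-membered ring.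

Key step: step 8

Remark: germacrane numbering of the target is used for all intermediates (ring C1–C10, lactone C11–C13 with C12 the carbonyl, C14 the carboxyl carbon, C15 the methyl on C4; C4′ is the carbon removed in step 9); where a name gives no descriptor, the SMILES string defines the configuration.

Step 1
Reactants: 1 dimethyl (2E,4E)-hexa-2,4-dienedioate
Product: 2 (2E,4E)-hexa-2,4-diene-1,6-diol
Conditions: i-Bu2AlH (4.4 equiv), CH2Cl2, −78 → 0 °C; aq. potassium sodium tartrate
Reagents that add atoms: none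
Why: Ester reduction with i-Bu2AlH should give the bis-allylic diol without touching the E,E-diene; no stereocentre is formed.

Step 2
Reactants: 2 (2E,4E)-hexa-2,4-diene-1,6-diol
Product: 3 [(2R,3R)-3-[(1E)-3-hydroxyprop-1-enyl]oxiran-2-yl]methanol
Conditions: Ti(OiPr)4 (10 mol%), D-(−)-diisopropyl tartrate (12 mol%), t-BuOOH (1.0 equiv), 4 Å MS, CH2Cl2, −25 °C
Reagents that add atoms: tert-butyl hydroperoxide CC(C)(C)OO
Why: Sharpless asymmetric epoxidation of one of the two equivalent allylic alcohol ends (one equivalent of peroxide, the first epoxide deactivating the remaining alkene); the D-(−)-tartrate titanium complex delivers oxygen to the face that gives the (2R,3R)-epoxide and so sets C8.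

Step 3
Reactants: 3 [(2R,3R)-3-[(1E)-3-hydroxyprop-1-enyl]oxiran-2-yl]methanol
Product: 4 (2S,3R,4E)-3-[(trimethylsilyl)ethynyl]hex-4-ene-1,2,6-triol
Conditions: Me3SiC≡CH, n-BuLi, toluene, 0 °C; Et2AlCl; then 3, CH2Cl2, 0 → 23 °C (4 equiv of alane)
Reagents that add atoms: (trimethylsilyl)acetylene C#C[Si](C)(C)C, delivered as diethyl[(trimethylsilyl)ethynyl]aluminium CC[Al](CC)C#C[Si](C)(C)C
Why: Alkynylalane opening of a 2,3-epoxy alcohol at the distal, here also allylic, carbon C7 with inversion should give the 1,2-diol and set C7 anti to the C8 hydroxyl.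

Step 4
Reactants: 4 (2S,3R,4E)-3-[(trimethylsilyl)ethynyl]hex-4-ene-1,2,6-triol
Product: 5 (2E,4R)-4-[(4S)-2,2-dimethyl-1,3-dioxolan-4-yl]-6-(trimethylsilyl)hex-2-en-5-yn-1-ol
Conditions: Me2C(OMe)2, pyridinium p-toluenesulfonate (cat.), acetone, 0 → 23 °C; then MeOH/H2O
Reagents that add atoms: 2,2-dimethoxypropane COC(C)(C)OC
Why: Acetalisation under thermodynamic control should select the 1,2-diol as the five-membered dioxolane and leave the remote allylic alcohol free.

Step 5
Reactants: 5 (2E,4R)-4-[(4S)-2,2-dimethyl-1,3-dioxolan-4-yl]-6-(trimethylsilyl)hex-2-en-5-yn-1-ol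
Product: 6 (2E,4R)-4-[(4S)-2,2-dimethyl-1,3-dioxolan-4-yl]hex-2-en-5-yn-1-ol
Conditions: K2CO3, MeOH, 23 °C
Reagents that add atoms: none
Why: Methanolysis of the alkynyl C–Si bond (protodesilylation) frees the terminal alkyne under conditions too mild to epimerise C7.

Step 6
Reactants: 6 (2E,4R)-4-[(4S)-2,2-dimethyl-1,3-dioxolan-4-yl]hex-2-en-5-yn-1-ol
Product: 8 (2E,4S)-5-bromo-4-[(4S)-2,2-dimethyl-1,3-dioxolan-4-yl]hexa-2,5-dien-1-ol, via alkenylalane 7 (not isolated)
Conditions: NiCl2(dppp) (3 mol%), i-Bu2AlH (2.4 equiv), THF, 0 → 23 °C; then N-bromosuccinimide, −78 → 0 °C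
Reagents that add atoms: N-bromosuccinimide O=C1CCC(=O)N1Br
Why: Nickel-catalysed α-selective hydroalumination of the terminal alkyne (one equivalent of hydride is spent on the hydroxyl) followed by bromodealumination with retention should give the 2-bromo-1-alkene needed at C11.

Step 7
Reactants: 8 (2E,4S)-5-bromo-4-[(4S)-2,2-dimethyl-1,3-dioxolan-4-yl]hexa-2,5-dien-1-ol
Product: 9 (5R,6R)-5,6-epoxide of 8 (trans-epoxy alcohol)
Conditions: Ti(OiPr)4 (10 mol%), D-(−)-diisopropyl tartrate (12 mol%), t-BuOOH, 4 Å MS, CH2Cl2, −20 °C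
Reagents that add atoms: tert-butyl hydroperoxide CC(C)(C)OO
Why: Sharpless asymmetric epoxidation of the E-allylic alcohol; reagent control by D-(−)-tartrate sets C5 and C6 (5R,6R), C6 with the configuration opposite to that needed in the lactone, and the electron-poor bromoalkene does not react.

Step 8
Reactants: 9 (5R,6R)-5,6-epoxide of 8
Product: 12 6,12-olide diol (trans-fused α-methylene-γ-butyrolactone with a 1,2-dihydroxyethyl group on C6 and the dioxolane on C7), via alkenyllithium 10 (not isolated), via epoxy acrylic acid 11 (not isolated)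
Conditions: t-BuLi (3.1 equiv), THF, −78 °C; CO2, −78 → 0 °C; then aq. citric acid (pH 3), 23 °C
Reagents that add atoms: carbon dioxide O=C=O
Why: Bromine–lithium exchange at −78 °C gives the C11 alkenyllithium 10 (the hydroxyl is carried as its lithium alkoxide), which adds to CO2 and forms the C11–C12 bond; on acidification the γ,δ-epoxy acrylic acid 11 cyclises by attack of the carboxyl oxygen on C6 of the epoxide, forming the O–C6 bond. The closest known reaction types are the carboxylation of alkenyllithium reagents and the acid-mediated lactonisation of γ,δ-epoxy acids. The lactone ring closes in the 5-exo-tet mode. C6 is set by inversion at the epoxide carbon fixed in step 7, so that the lactone oxygen on C6 and C8 on C7 end up trans; C7 is not touched. The step needs the exchange to outrun attack of the organolithium on the epoxide, which −78 °C and the fast exchange of alkenyl bromides with two equivalents of t-BuLi should secure. It also needs opening at C6 rather than 6-endo opening at C5, which the ring size and the usual distal opening of 2,3-epoxy alcohols should secure.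

Step 9
Reactants: 12 6,12-olide diol
Product: 13 C5 aldehyde (lactone with CHO on C6)
Conditions: NaIO4, THF/H2O (pH 7 phosphate buffer), 0 °C
Reagents that add atoms: none
Why: Periodate glycol cleavage of the only free 1,2-diol should remove C4′ as formaldehyde and give the C5 aldehyde under neutral conditions that do not epimerise C6.

Step 10
Reactants: 13 C5 aldehyde
Product: 14 (Z)-iodoalkene (lactone with a (1Z)-2-iodoprop-1-enyl group on C6)
Conditions: EtPPh3I, n-BuLi, THF, 23 °C; I2, −78 °C; NaN(SiMe3)2, −78 °C; then 13, −78 → −20 °C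
Reagents that add atoms: ethyltriphenylphosphonium iodide CC[P+](c1ccccc1)(c1ccccc1)c1ccccc1.[I-]; iodine II
Why: Stork–Zhao-type Wittig olefination with (1-iodoethylidene)triphenylphosphorane should give the (Z)-iodoalkene (iodine cis to C6, methyl trans) under kinetic control, the aldehyde reacting far faster at −78 °C than the methylene lactone.

Step 11
Reactants: 14 (Z)-iodoalkene
Product: 15 C8,C9-diol
Conditions: AcOH/H2O (4:1), 40 °C
Reagents that add atoms: none
Why: Acid-catalysed acetal hydrolysis frees the C8/C9 diol at a stage where no acid-labile epoxide is present.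

Step 12
Reactants: 15 C8,C9-diol
Product: 16 C9 tert-butyldimethylsilyl ether of 15
Conditions: t-BuMe2SiCl (1.05 equiv), imidazole, CH2Cl2, −20 → 0 °C
Reagents that add atoms: tert-butyldimethylsilyl chloride CC(C)(C)[Si](C)(C)Cl
Why: Selective silylation of the primary C9 hydroxyl over the hindered secondary C8 hydroxyl.

Step 13
Reactants: 17 methyl (2Z)-2-methylbut-2-enoate (methyl angelate)
Product: 18 (2Z)-2-methylbut-2-en-1-ol
Conditions: i-Bu2AlH (2.2 equiv), CH2Cl2, −78 °C
Reagents that add atoms: none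
Why: Ester reduction gives the allylic alcohol with the Z geometry of the angelate unchanged.

Step 14
Reactants: 18 (2Z)-2-methylbut-2-en-1-ol
Product: 19 [(2S,3R)-2,3-dimethyloxiran-2-yl]methanol
Conditions: Ti(OiPr)4 (10 mol%), L-(+)-diethyl tartrate (12 mol%), t-BuOOH, 4 Å MS, CH2Cl2, −20 °C
Reagents that add atoms: tert-butyl hydroperoxide CC(C)(C)OO
Why: Sharpless asymmetric epoxidation; L-(+)-tartrate sets both epoxide carbons (2S,3R) and the Z-alkene fixes the two methyl groups trans on the oxirane.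

Step 15
Reactants: 19 [(2S,3R)-2,3-dimethyloxiran-2-yl]methanol
Product: 20 (2R,3R)-2,3-dimethyloxirane-2-carboxylic acid
Conditions: TEMPO (10 mol%), PhI(OAc)2 (2.2 equiv), MeCN/H2O (1:1), 23 °C
Reagents that add atoms: water O
Why: TEMPO/PhI(OAc)2 oxidation of the primary alcohol through the aldehyde hydrate gives the acid without touching the epoxide (the C2 descriptor changes only through the priority rules).

Step 16
Reactants: 16 C9 silyl ether; 20 (2R,3R)-2,3-dimethyloxirane-2-carboxylic acid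
Product: 21 C8 (2R,3R)-2,3-dimethyloxirane-2-carboxylate of 16
Conditions: DCC, DMAP, CH2Cl2, 0 → 23 °C
Reagents that add atoms: none
Why: Steglich esterification acylates the secondary C8 hydroxyl with the epoxy acid; no stereocentre is involved.

Step 17
Reactants: 22 prop-2-yn-1-ol
Product: 24 (2Z)-3-(tributylstannyl)prop-2-en-1-ol, via cyclic alkenylaluminate 23 (not isolated)
Conditions: LiAlH4, THF, 0 → 23 °C; then Bu3SnOTf, −78 → 23 °C
Reagents that add atoms: tributyltin trifluoromethanesulfonate CCCC[Sn](CCCC)(CCCC)OS(=O)(=O)C(F)(F)F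
Why: trans-Hydroalumination of the propargylic alkoxide places aluminium on C3 cis to the CH2O group in a cyclic aluminate, and tin-for-aluminium exchange with retention should give the Z-stannane.

Step 18
Reactants: 21 iodoalkene ester; 24 (2Z)-3-(tributylstannyl)prop-2-en-1-ol
Product: 25 (2Z,4Z)-dienol (C1 hydroxyl; (Z)-CH=CH–CH2OH in place of iodine)
Conditions: Pd2(dba)3 (5 mol%), AsPh3, CuI, N-methylpyrrolidone, 23 °C
Reagents that add atoms: none
Why: Stille coupling with retention at both alkenyl carbons should give the (2Z,4Z)-dienol; copper-assisted transmetallation at room temperature is chosen to outrun insertion of the alkenylpalladium into the methylene lactone.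

Step 19
Reactants: 25 (2Z,4Z)-dienol
Product: 26 cis-2,3-epoxy alcohol (C2 and C3 as in the target)
Conditions: Ti(OiPr)4 (1.0 equiv), D-(−)-diethyl tartrate (1.2 equiv), t-BuOOH, 4 Å MS, CH2Cl2, −20 °C
Reagents that add atoms: tert-butyl hydroperoxide CC(C)(C)OO
Why: Sharpless asymmetric epoxidation is directed by the C1 hydroxyl to the adjacent Z-alkene only; D-(−)-tartrate sets C2 and C3 and the Z geometry makes the epoxide cis.

Step 20
Reactants: 26 cis-2,3-epoxy alcohol
Product: 27 2,3:4,5-bis-epoxy alcohol (C2–C5 as in the target)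
Conditions: 1,2:4,5-di-O-isopropylidene-β-D-erythro-2,3-hexodiulo-2,6-pyranose (30 mol%), KHSO5 (as 2KHSO5·KHSO4·K2SO4), K2CO3, Na2B4O7 buffer (pH 10.5), Bu4NHSO4, MeCN/CH2(OMe)2/H2O, 0 °C
Reagents that add atoms: potassium peroxymonosulfate [K+].[O-]S(=O)(=O)OO
Why: Shi epoxidation: the chiral dioxirane attacks the only electron-rich alkene left (the methylene lactone is electron-poor) through the spiro transition state, which for this trisubstituted alkene (methyl trans to C6) should place oxygen on the face giving 4R,5R by reagent control.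

Step 21
Reactants: 27 bis-epoxy alcohol
Product: 28 bis-epoxy aldehyde (C1 CHO)
Conditions: Dess–Martin periodinane, NaHCO3, CH2Cl2, 0 → 23 °C
Reagents that add atoms: none
Why: Dess–Martin oxidation gives the α,β-epoxy aldehyde under buffered conditions that do not open the epoxides.

Step 22
Reactants: 29 bromoacetyl bromide; 30 2-(trimethylsilyl)ethanol
Product: 31 2-(trimethylsilyl)ethyl bromoacetate
Conditions: pyridine, CH2Cl2, 0 °C
Reagents that add atoms: none
Why: Acylation of the alcohol by the acid bromide.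

Step 23
Reactants: 31 2-(trimethylsilyl)ethyl bromoacetate
Product: 33 2-(trimethylsilyl)ethyl (triphenyl-λ5-phosphanylidene)acetate, via phosphonium bromide 32 (not isolated)
Conditions: PPh3, toluene, 23 °C; then aq. NaOH, CH2Cl2
Reagents that add atoms: triphenylphosphine c1ccc(cc1)P(c1ccccc1)c1ccccc1
Why: Alkylation of the phosphine and deprotonation of the salt give the stabilised Wittig ylide.

Step 24
Reactants: 28 bis-epoxy aldehyde; 33 stabilised ylide
Product: 35 (Z)-2-iodo enoate (CH=C(I)CO2CH2CH2SiMe3 at C1/C10, iodine cis to C2), via iodo ylide 34 (not isolated)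
Conditions: 33, N-iodosuccinimide, CH2Cl2, −20 °C; then K2CO3 and 28, 0 → 23 °C
Reagents that add atoms: N-iodosuccinimide O=C1CCC(=O)N1I
Why: Iodination of the stabilised ylide and Wittig olefination in one flask should give the (Z)-2-iodo enoate (ester trans to C2, iodine cis), the usual outcome for stabilised α-halo ylides.

Step 25
Reactants: 35 (Z)-2-iodo enoate
Product: 36 C9 alcohol
Conditions: HF·pyridine, pyridine, THF, 0 °C
Reagents that add atoms: none
Why: Fluoride-mediated desilylation of the primary silyl ether under pyridine-buffered conditions that should leave the epoxides and the silylethyl ester intact.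

Step 26
Reactants: 36 C9 alcohol
Product: 37 C9 aldehyde
Conditions: Dess–Martin periodinane, NaHCO3, CH2Cl2, 0 °C
Reagents that add atoms: none
Why: Dess–Martin oxidation to the α-acyloxy aldehyde, which is used at once to avoid epimerisation at C8.

Step 27
Reactants: 37 C9 aldehyde
Product: 38 macrocyclic 9S alcohol
Conditions: CrCl2 (10 equiv), NiCl2 (0.1 equiv), DMSO/THF, 0.002 M, 23 °C
Reagents that add atoms: none
Why: Intramolecular Nozaki–Hiyama–Kishi reaction: the alkenylchromium from the iodo enoate adds to the C9 aldehyde with retention of the C1=C10 geometry and closes the ten-membered ring; with the chromium-bound aldehyde oxygen and the C8 acyloxy group both on the periphery of the forming ring, the 8,9-trans (9S) carbinol is expected.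

Step 28
Reactants: 38 macrocyclic 9S alcohol
Product: 39 2-(trimethylsilyl)ethyl ester of the target
Conditions: Ac2O, DMAP, pyridine, CH2Cl2, 0 °C
Reagents that add atoms: acetic anhydride CC(=O)OC(C)=O
Why: DMAP-catalysed acetylation of the C9 hydroxyl, fast enough to prevent acyl migration from O8.

Step 29
Reactants: 39 2-(trimethylsilyl)ethyl ester of the target
Product: 40 target
Conditions: Bu4NF, AcOH (1:1), THF, 0 → 23 °C
Reagents that add atoms: none
Why: Fluoride-induced fragmentation of the 2-(trimethylsilyl)ethyl ester (loss of ethylene and Me3SiF) should free the C14 acid without touching the acetate, the epoxy ester, the lactone or the epoxides.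

Compound list
1 | dimethyl (2E,4E)-hexa-2,4-dienedioate | COC(=O)/C=C/C=C/C(=O)OC | starting material
2 | (2E,4E)-hexa-2,4-diene-1,6-diol | OC/C=C/C=C/CO | intermediate
3 | [(2R,3R)-3-[(1E)-3-hydroxyprop-1-enyl]oxiran-2-yl]methanol | OC[C@H]1O[C@@H]1/C=C/CO | intermediate
4 | (2S,3R,4E)-3-[(trimethylsilyl)ethynyl]hex-4-ene-1,2,6-triol | OC[C@@H](O)[C@@H](C#C[Si](C)(C)C)/C=C/CO | intermediate
5 | (2E,4R)-4-[(4S)-2,2-dimethyl-1,3-dioxolan-4-yl]-6-(trimethylsilyl)hex-2-en-5-yn-1-ol | CC1(C)OC[C@@H](O1)[C@@H](C#C[Si](C)(C)C)/C=C/CO | intermediate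
6 | (2E,4R)-4-[(4S)-2,2-dimethyl-1,3-dioxolan-4-yl]hex-2-en-5-yn-1-ol | CC1(C)OC[C@@H](O1)[C@@H](C#C)/C=C/CO | intermediate
7 | C11 diisobutylalane of 6 (2-alanyl-1-alkene, hydroxyl as aluminium alkoxide) | CC1(C)OC[C@@H](O1)[C@@H](C(=C)[Al](CC(C)C)CC(C)C)/C=C/CO[Al](CC(C)C)CC(C)C | intermediate
8 | (2E,4S)-5-bromo-4-[(4S)-2,2-dimethyl-1,3-dioxolan-4-yl]hexa-2,5-dien-1-ol | CC1(C)OC[C@@H](O1)[C@@H](C(Br)=C)/C=C/CO | intermediate
9 | (5R,6R)-5,6-epoxide of 8 (trans-epoxy alcohol, germacrane locants) | CC1(C)OC[C@@H](O1)[C@@H](C(Br)=C)[C@H]2O[C@@H]2CO | intermediate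
10 | C11 alkenyllithium of 9 (lithium in place of bromine, lithium alkoxide) | CC1(C)OC[C@@H](O1)[C@@H](C([Li])=C)[C@H]2O[C@@H]2CO[Li] | intermediate
11 | epoxy acrylic acid (9 with CO2H in place of bromine) | CC1(C)OC[C@@H](O1)[C@@H](C(=C)C(=O)O)[C@H]2O[C@@H]2CO | intermediate
12 | 6,12-olide diol: trans-fused α-methylene-γ-butyrolactone (6S,7R) with (5R)-CH(OH)CH2OH on C6 and the (4S)-2,2-dimethyl-1,3-dioxolan-4-yl group on C7 | C=C1C(=O)O[C@H]([C@H](O)CO)[C@H]1[C@H]1COC(C)(C)O1 | intermediate
13 | C5 aldehyde: 12 with CHO on C6 in place of the dihydroxyethyl group | C=C1C(=O)O[C@H](C=O)[C@H]1[C@H]1COC(C)(C)O1 | intermediate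
14 | (Z)-iodoalkene: 13 with CH=C(I)CH3 in place of CHO (iodine cis to C6) | C=C1C(=O)O[C@H](/C=C(/C)I)[C@H]1[C@H]1COC(C)(C)O1 | intermediate
15 | C8,C9-diol from 14 | C=C1C(=O)O[C@H](/C=C(/C)I)[C@H]1[C@H](O)CO | intermediate
16 | C9 tert-butyldimethylsilyl ether of 15 | C=C1C(=O)O[C@H](/C=C(/C)I)[C@H]1[C@H](O)CO[Si](C)(C)C(C)(C)C | intermediate
17 | methyl (2Z)-2-methylbut-2-enoate (methyl angelate) | C/C=C(/C)C(=O)OC | starting material
18 | (2Z)-2-methylbut-2-en-1-ol | C/C=C(/C)CO | intermediate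
19 | [(2S,3R)-2,3-dimethyloxiran-2-yl]methanol | OC[C@]1(C)O[C@@H]1C | intermediate
20 | (2R,3R)-2,3-dimethyloxirane-2-carboxylic acid | OC(=O)[C@]1(C)O[C@@H]1C | intermediate
21 | C8 (2R,3R)-2,3-dimethyloxirane-2-carboxylate of 16 | C=C1C(=O)O[C@H](/C=C(/C)I)[C@H]1[C@H](OC(=O)[C@]1(C)O[C@@H]1C)CO[Si](C)(C)C(C)(C)C | intermediate
22 | prop-2-yn-1-ol | C#CCO | starting material
23 | lithium 2,2-dihydro-1,2-oxaluminol-2-ide (cyclic Z-alkenylaluminate) | [Li+].[AlH2-]1OCC=C1 | intermediate
24 | (2Z)-3-(tributylstannyl)prop-2-en-1-ol | CCCC[Sn](CCCC)(CCCC)/C=C\CO | intermediate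
25 | (2Z,4Z)-dienol: 21 with (Z)-CH=CH–CH2OH in place of iodine | C=C1C(=O)O[C@H](/C=C(/C)\C=C/CO)[C@H]1[C@H](OC(=O)[C@]1(C)O[C@@H]1C)CO[Si](C)(C)C(C)(C)C | intermediate
26 | cis-2,3-epoxy alcohol from 25 (C2, C3 as in the target; C4=C5 Z) | C=C1C(=O)O[C@H](/C=C(/C)[C@@H]2O[C@@H]2CO)[C@H]1[C@H](OC(=O)[C@]1(C)O[C@@H]1C)CO[Si](C)(C)C(C)(C)C | intermediate
27 | 2,3:4,5-bis-epoxy alcohol (C2–C5 as in the target, C1 hydroxyl) | C=C1C(=O)O[C@H]([C@H]2O[C@@]2(C)[C@@H]2O[C@@H]2CO)[C@H]1[C@H](OC(=O)[C@]1(C)O[C@@H]1C)CO[Si](C)(C)C(C)(C)C | intermediate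
28 | bis-epoxy aldehyde (27 with C1 CHO) | C=C1C(=O)O[C@H]([C@H]2O[C@@]2(C)[C@@H]2O[C@@H]2C=O)[C@H]1[C@H](OC(=O)[C@]1(C)O[C@@H]1C)CO[Si](C)(C)C(C)(C)C | intermediate
29 | bromoacetyl bromide | BrCC(Br)=O | starting material
30 | 2-(trimethylsilyl)ethanol | C[Si](C)(C)CCO | starting material
31 | 2-(trimethylsilyl)ethyl bromoacetate | C[Si](C)(C)CCOC(=O)CBr | intermediate
32 | [2-oxo-2-[2-(trimethylsilyl)ethoxy]ethyl]triphenylphosphonium bromide | C[Si](C)(C)CCOC(=O)C[P+](c1ccccc1)(c1ccccc1)c1ccccc1.[Br-] | intermediate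
33 | 2-(trimethylsilyl)ethyl (triphenyl-λ5-phosphanylidene)acetate | C[Si](C)(C)CCOC(=O)C=P(c1ccccc1)(c1ccccc1)c1ccccc1 | intermediate
34 | 2-(trimethylsilyl)ethyl iodo(triphenyl-λ5-phosphanylidene)acetate | C[Si](C)(C)CCOC(=O)C(I)=P(c1ccccc1)(c1ccccc1)c1ccccc1 | intermediate
35 | (Z)-2-iodo enoate: 28 with CH=C(I)CO2CH2CH2SiMe3 in place of CHO (iodine cis to C2) | C=C1C(=O)O[C@H]([C@H]2O[C@@]2(C)[C@@H]2O[C@@H]2/C=C(\I)C(=O)OCC[Si](C)(C)C)[C@H]1[C@H](OC(=O)[C@]1(C)O[C@@H]1C)CO[Si](C)(C)C(C)(C)C | intermediate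
36 | C9 alcohol (35 without the silyl ether) | C=C1C(=O)O[C@H]([C@H]2O[C@@]2(C)[C@@H]2O[C@@H]2/C=C(\I)C(=O)OCC[Si](C)(C)C)[C@H]1[C@H](OC(=O)[C@]1(C)O[C@@H]1C)CO | intermediate
37 | C9 aldehyde from 36 | C=C1C(=O)O[C@H]([C@H]2O[C@@]2(C)[C@@H]2O[C@@H]2/C=C(\I)C(=O)OCC[Si](C)(C)C)[C@H]1[C@H](OC(=O)[C@]1(C)O[C@@H]1C)C=O | intermediate
38 | 2-(trimethylsilyl)ethyl ester of the 9-O-deacetyl derivative of the target (9S alcohol) | C=C1C(=O)O[C@H]2[C@H]1[C@H](OC(=O)[C@]1(C)O[C@@H]1C)[C@@H](O)/C(C(=O)OCC[Si](C)(C)C)=C\[C@H]1O[C@H]1[C@]1(C)O[C@H]21 | intermediate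
39 | 2-(trimethylsilyl)ethyl ester of the target | C=C1C(=O)O[C@H]2[C@H]1[C@H](OC(=O)[C@]1(C)O[C@@H]1C)[C@@H](OC(C)=O)/C(C(=O)OCC[Si](C)(C)C)=C\[C@H]1O[C@H]1[C@]1(C)O[C@H]21 | intermediate
40 | target | C=C1C(=O)O[C@H]2[C@H]1[C@H](OC(=O)[C@]1(C)O[C@@H]1C)[C@@H](OC(C)=O)/C(C(=O)O)=C\[C@H]1O[C@H]1[C@]1(C)O[C@H]21 | target

Total step count: 29. Longest linear sequence: 23 steps (steps 1–12, 16, 18–21 and 24–29).

Steps most likely to fail

Step 27 (chromium/nickel ring closure). The alkenylchromium may eliminate onto the neighbouring C2–C3 epoxide to give an allene. The strained ring may also close too slowly, so that proto-deiodination or dimerisation wins, and addition to the aldehyde may show low facial selectivity at C9. The fallback closes the ring before the C2–C3 epoxide exists and sets out from 25. Shi epoxidation with the same ketone should take the trisubstituted alkene of the dienol first and give the 4,5-epoxy (2Z)-allylic alcohol F1. Dess–Martin oxidation gives the (2Z)-enal F2, and iodination/Wittig olefination with 33 and N-iodosuccinimide gives the iodo dienoate F3. HF·pyridine then gives the C9 alcohol F4 and Dess–Martin oxidation the C9 aldehyde F5. CrCl2/NiCl2 closes the ring to the macrocyclic dienoate carbinol F6, in which the alkenylchromium has no allylic epoxide. Dimethyldioxirane then epoxidises the C2=C3 alkene of F6 from the open outer face, and the route comes back at 38.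

Step 20 (Shi epoxidation). The spiro transition state may be congested by the cis substituent C3 and its epoxide, so that the face selectivity drops. At pH 10.5 the methylene lactone may also suffer hydrolysis or conjugate addition. The fallback installs the 4,5-epoxide by hydroxyl-directed Sharpless chemistry and sets out from 21. Stille coupling with (tributylstannyl)methanol gives the (Z)-allylic alcohol F7. Sharpless epoxidation with L-(+)-diethyl tartrate gives the 4,5-epoxy alcohol F8, and Dess–Martin oxidation the 4,5-epoxy aldehyde F9. Stork–Zhao olefination with (iodomethylidene)triphenylphosphorane gives the (Z)-iodoalkene F10, and a second Stille coupling with (tributylstannyl)methanol the 4,5-epoxy (2Z)-allylic alcohol F11. Sharpless epoxidation of F11 with D-(−)-diethyl tartrate comes back at 27.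

Step 18 (Stille coupling). The alkenylpalladium intermediate may insert into the nearby methylene lactone (5-exo Heck-type cyclisation) before transmetallation, the stannane may be protodestannylated, or the Z,Z-diene may isomerise. The fallback sets out from 21 and builds the C2=C3 alkene by reduction instead. Sonogashira coupling with prop-2-yn-1-ol 22 (Pd(PPh3)2Cl2, CuI, Et3N, 23 °C) should be fast enough to avoid the insertion and gives the enynol F12. cis-Selective semi-reduction of the alkyne with copper- and silver-activated zinc in MeOH/H2O comes back at 25.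

Further compounds
F1 | step 27 | 4,5-epoxy (2Z)-allylic alcohol (25 with the 4S,5R epoxide) | C=C1C(=O)O[C@H]([C@H]2O[C@@]2(C)/C=C\CO)[C@H]1[C@H](OC(=O)[C@]1(C)O[C@@H]1C)CO[Si](C)(C)C(C)(C)C
F2 | step 27 | (2Z)-enal from F1 (C1 CHO) | C=C1C(=O)O[C@H]([C@H]2O[C@@]2(C)/C=C\C=O)[C@H]1[C@H](OC(=O)[C@]1(C)O[C@@H]1C)CO[Si](C)(C)C(C)(C)C
F3 | step 27 | iodo dienoate: F2 with CH=C(I)CO2CH2CH2SiMe3 in place of CHO (2Z; iodine cis to C2) | C=C1C(=O)O[C@H]([C@H]2O[C@@]2(C)/C=C\C=C(/I)C(=O)OCC[Si](C)(C)C)[C@H]1[C@H](OC(=O)[C@]1(C)O[C@@H]1C)CO[Si](C)(C)C(C)(C)C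
F4 | step 27 | C9 alcohol from F3 | C=C1C(=O)O[C@H]([C@H]2O[C@@]2(C)/C=C\C=C(/I)C(=O)OCC[Si](C)(C)C)[C@H]1[C@H](OC(=O)[C@]1(C)O[C@@H]1C)CO
F5 | step 27 | C9 aldehyde from F4 | C=C1C(=O)O[C@H]([C@H]2O[C@@]2(C)/C=C\C=C(/I)C(=O)OCC[Si](C)(C)C)[C@H]1[C@H](OC(=O)[C@]1(C)O[C@@H]1C)C=O
F6 | step 27 | macrocyclic 9S carbinol with a (Z)-C2=C3 alkene in place of the 2,3-epoxide of 38 | C=C1C(=O)O[C@H]2[C@H]1[C@H](OC(=O)[C@]1(C)O[C@@H]1C)[C@@H](O)/C(C(=O)OCC[Si](C)(C)C)=C\C=C/[C@]1(C)O[C@H]21
F7 | step 20 | (Z)-allylic alcohol: 21 with CH2OH in place of iodine | C=C1C(=O)O[C@H](/C=C(/C)CO)[C@H]1[C@H](OC(=O)[C@]1(C)O[C@@H]1C)CO[Si](C)(C)C(C)(C)C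
F8 | step 20 | 4,5-epoxy alcohol from F7 (C3 hydroxyl) | C=C1C(=O)O[C@H]([C@H]2O[C@@]2(C)CO)[C@H]1[C@H](OC(=O)[C@]1(C)O[C@@H]1C)CO[Si](C)(C)C(C)(C)C
F9 | step 20 | 4,5-epoxy aldehyde from F8 (C3 CHO) | C=C1C(=O)O[C@H]([C@H]2O[C@@]2(C)C=O)[C@H]1[C@H](OC(=O)[C@]1(C)O[C@@H]1C)CO[Si](C)(C)C(C)(C)C
F10 | step 20 | (Z)-iodoalkene from F9 (CH=CHI on C4) | C=C1C(=O)O[C@H]([C@H]2O[C@@]2(C)/C=C\I)[C@H]1[C@H](OC(=O)[C@]1(C)O[C@@H]1C)CO[Si](C)(C)C(C)(C)C
F11 | step 20 | 4,5-epoxy (2Z)-allylic alcohol from F10 (same structure as F1) | C=C1C(=O)O[C@H]([C@H]2O[C@@]2(C)/C=C\CO)[C@H]1[C@H](OC(=O)[C@]1(C)O[C@@H]1C)CO[Si](C)(C)C(C)(C)C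
F12 | step 18 | enynol: 21 with C≡C–CH2OH in place of iodine | C=C1C(=O)O[C@H](/C=C(/C)C#CCO)[C@H]1[C@H](OC(=O)[C@]1(C)O[C@@H]1C)CO[Si](C)(C)C(C)(C)C
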